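Tuesday's flask still held 6.1% of leftover substrate at 60.0 s, and I wanted the leftover at the asked time.

| flask | substrate | coupling partner | remark | time |
|---|---|---|---|---|
| Tuesday's | 1 M (in portions, 4) | 1 M | the very flask that is asked about, followed so far; portions every 30 s |  |
| Sunday's | 0.50 M (in portions, 4) | 1 M | run made earlier; portions every 30 s |  |
| flask | 1.0 M (in portions, 4) | 1.00 M | the portions of substrate follow each other after 30 s, the first at the start | 2.0 min |

| run | time / s | intermediate B / % | intermediate C / % | substrate / % | intermediate A / % | product / % |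
|---|---|---|---|---|---|---|
| Tuesday's | 10.0 | 0.6 | 0.1 | 9.6 | 13.2 | 0 |
| Tuesday's | 20.0 | 1.0 | 0 | 5.6 | 17.9 | 0.2 |
| Tuesday's | 30.0 | 2.9 | 0.2 | 1.4 | 19.1 | 0 |
| Tuesday's | 40.0 | 4.6 | 0.3 | 15.2 | 30.3 | 0 |
| Tuesday's | 50.0 | 6.9 | 0.4 | 9.6 | 35.1 | 0.4 |
| Tuesday's | 60.0 | 8.0 | 0 | 6.1 | 36.0 | 0 |
| Sunday's | 10.0 | 1.0 | 0.4 | 9.8 | 14.2 | 0 |
| Sunday's | 15.0 | 0.9 | 0.8 | 6.9 | 16.9 | 0 |
| Sunday's | 25.0 | 3.2 | 0.9 | 2.0 | 19.6 | 0 |
| Sunday's | 40.0 | 4.1 | 0 | 12.1 | 32.0 | 0 |
| Sunday's | 50.0 | 6.0 | 0 | 7.1 | 36.2 | 0 |

(standard deviation of a reading: 0.5 percentage points)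

* the species in which most of what was charged as substrate, at 2.0 min sits (intermediate A / intermediate B / product / intermediate C / substrate)
* the largest share itself, whichever of these holds it, in percent of the substrate charged

- a reading at the moment of an addition is taken just before it
- percentages count the whole charge, also what has not yet gone in

In Tuesday's flask the first portion of substrate fell at 0.0961 s⁻¹ and the second at 0.0457 s⁻¹, slower. I treated the portions as one dose with a mean time in the flask of 75.0 s. Substrate and coupling partner were charged equally, so I used a Damköhler number, rate times time: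

first round: leftover = 1/(1 + 7.21) = 12.2%

second round, with the later rate: leftover = 1/(1 + 3.42) = 22.6%

What reacted still had to be divided. I read the split ratio, intermediate B over intermediate A, from Tuesday's last reading: 0.222. It had risen from 0.152 at 30.0 s, so holding it steady was my gamble. The ratio cannot say how much reacted, so it needs the leftover:

intermediate A = (1 − leftover)/(1 + ratio) = 63.3%

The forecast named intermediate A too, but at 55%, with intermediate B at 25 and the step to it “first order at about 0.006 /s”. My figure was higher.

At 2.0 min the flask gave intermediate A at 61.7%.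

    intermediate C → product (k = 7.82 × 10⁻⁴ s⁻¹)
    intermediate A ⇌ intermediate B (K = 0.238, k = 0.0155 s⁻¹)
    substrate + coupling partner → intermediate A (k = 0.0999 M⁻¹ s⁻¹)
    coupling partner + intermediate B → intermediate C (k = 0.00365 M⁻¹ s⁻¹)
    coupling partner ⇌ dormant form (K = 0.470, k = 0.00557 s⁻¹)

Intermediate B stood at 13.5%, against the forecast's 25, and the relaxation half-life between the two intermediates, 0.143 min, is short against the run. With the flask's leftover substrate of 23.9%, the split ratio gives 62.3% for intermediate A. In the neighbour with 0.60 M of coupling partner, 47.9% of the substrate is left, so the ratio gives 42.6%. The computed amount is 42.3%, and there substrate holds most.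

The earlier runs and the new flask were computed from invented constants; scatter was added.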